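## Structural features

The target is a trans-fused decalin (ring A: C1–C5 and C10; ring B: C5–C10) joined through C9 to the chain C11–C12–C13(CH3)=C14–C15(OH), which ends at C16, the O–CH carbon of a 4-methylfuran-2(5H)-one. Ring A holds two quaternary carbons, C4 (α-CO2Me, β-CH3) and C10 (β-CH3), on either side of the ring-fusion methine C5 (α-H), so the two methyl groups are 1,3-diaxial. Ring B adds C6 (α-OH, equatorial), C8 (α-OH, β-CH3) and C9 (β side chain, α-H); C8, C9 and C10 are contiguous, and C9 carries its substituent cis to the C10 methyl. The chain contains an E-trisubstituted olefin and the vicinal pair C15 (S) and C16 (S), a threo diol whose second oxygen is the lactone oxygen; no ring stereocentre can control this pair. Fragile groups are the tertiary 8-hydroxyl β to the C6 oxygen (dehydration, retro-aldol at the ketone stage), the butenolide (acidic C16–H, conjugate acceptor) and the allylic C15 carbinol; the ester on the quaternary C4 is hindered and robust. The real difficulty lies in the congested C4–C5–C10 triad and in C9, where the carbon substituent must sit on the face that electrophiles avoid. The key step exploits the two oxygens at C6 and C8 that flank the C7 methylene of ring B: this is the pattern of a cyclohexane-1,3-dione, whose C6 carbonyl can begin as an ester on C5 of ring A and whose C7–C8–C9 unit can begin as an acetonyl group on C10.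

## Logic of the disconnections

C13=C14 of 38 is cut first, giving 28 and 37. The cut separates the ring stereocentres from the C15/C16 pair, so each half is made with its own control element. The forward step is an olefin cross-metathesis of a 1,1-disubstituted olefin with a secondary allylic alcohol; it must be E-selective and must tolerate three free hydroxyls and the butenolide.

In ring B, the C6–H bond of 28 is traced to the ketone 27, the C7–H bond of 27 to the C7–O bond of 26, and the epoxide of 26 to the C7=C8 olefin of 25. A nucleophilic epoxidation touches only the conjugated olefin and leaves the isolated one, and it places O8 on the α face, away from the C10 methyl. The demand is that the C6 reduction gives the equatorial alcohol, although hydride would arrive from the open α face.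

C8–C17 of 25 is cut to give 24 and a methyl cuprate, and the O8–S bond of 24 leads back to 23. This turns the C8 carbonyl of a 1,3-dione into the methyl-bearing olefin carbon. The demand is that sulfonylation distinguishes O8 from O6.

C9–C11 of 23 is cut to give 18 and 20 (by way of 21). The 1,3-dione can be alkylated at C9 through its dianion. The electrophile is expected to enter trans to the C10 methyl, so the C9 hydrogen must be introduced last: 21 is converted into 22, in which C9 is trigonal, and 22 is protonated from the α face to give 23.

C6–C7 of 18 is cut to give 17. This opens ring B to a ring A diester with an acetonyl group on C10 and removes one ring and the 1,3-dicarbonyl. The forward Claisen condensation must choose the C7 enolate and the C6 ester over the C9 enolate and the C18 ester, and must keep or restore the trans ring fusion at C5.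

C9–C10 of 17 is cut through 16 to 14 and 2-methoxypropene. A [3,3] shift from an oxygen on C2 builds the quaternary C10 with the acetonyl group already at the ketone oxidation level, and the C2 oxygen disappears as the C1=C2 olefin that is then hydrogenated. The demand is a C2 carbinol of defined configuration, cis to the C4 ester.

14 is traced to 13 (C2 ketone), and 13 to 12 by removal of the C1=C10 unsaturation. The enone is the point where C10 becomes trigonal, so its configuration in the cycloadduct is irrelevant.

C3–C4 and C5–C10 of 12 (through 11 and 9) are cut to give 6 and 8. A Diels–Alder reaction sets C4 and C5 from the E geometry of the dienophile and the absolute sense from the auxiliary. A diene terminus bearing both C10 substituents would carry a cis substituent that disfavours the s-cis conformer, so 8 carries only the E methyl and an activating silyloxy group at C2. The demand is that the diene CH2 terminus bonds to the fully substituted C4.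

6 is cut at the N-acyl bond to 3 and 4, and C4=C5 of 3 is cut to 1 and 2 (Wittig). Both carbonyl groups of the dienophile arrive at the carboxyl oxidation level and are differentiated from the start.

37 is traced to 36 (acetal removal), and the lactone and the C–CH3 bond of 36 to the ynoate 34 by syn-carbocupration. C15–C16 of 34 is cut to 30 and 32. A Z-γ-alkoxyallylborane sets the threo pair in one step with reagent control. The demand is clean 1,2-addition to an aldehyde that also carries an ynoate.

The small pieces come from 19 (for 20), 29 (for 30) and 31 (for 32) by one functional-group change each.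

## Other disconnections considered

Alternative 1: The cut is the C18–O bond of a 6,18-ether, so the carboxyl carbon C18 is traced to the 4α-methyl of (+)-sclareolide A1, and rings A and B with C5, C8, C9 and C10 come from the chiral pool. In the forward key step, 6α-hydroxysclareolide A2 would be converted into its hypoiodite (PhI(OAc)2, I2, visible light). The 6α-oxygen radical should abstract hydrogen from the equatorial 4α-methyl through a six-membered transition state, and the resulting iodide should close to 6α,18-epoxysclareolide A3. In its favour: the configurations at C8, C9 and C10, which cost steps 8, 9, 14, 17 and 18 of the chosen plan, are present from the start, and the two C4 methyls are distinguished by proximity alone. Against it: A2 first needs a site- and face-selective oxygenation of the unactivated C6 of A1; the alkoxy radical can fragment or be oxidised to the ketone; the ether carbon of A3 must still be raised to the carboxyl level and opened to the methyl ester; and the lactone carbon of A1 must be extended by the whole C13–C16 unit. On structure this alternative is the better of the two for the ring stereocentres. On mechanism it is a radical relay, set against an ionic, thermodynamically driven ring closure. On step economy it should be shorter up to the stage of 28 if A2 is accessible, whereas the chosen plan carries C18 at the ester level from step 1 and does not depend on C–H oxidation selectivity.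

Alternative 2: The cuts are C14–C15 and the C13–CH3 bond. In the forward key step the terminal alkyne of the bis-silyl ether A4 would be methylaluminated (AlMe3, Cp2ZrCl2); the E-alkenyl metal, after exchange to zinc with a chiral amino alcohol, would add to 3-methylfuran-2-carbaldehyde A5 to give the furyl carbinol A6. In its favour: the E geometry follows from syn-carbometalation and is more secure than the cross-metathesis of step 25, and the coupling is convergent and sets C15 by ligand control. Against it: AlMe3 must spare the ester; two silyl ethers are needed; and, above all, C16 is not yet a stereocentre in A6. The furan must be oxidised to the butenolide with control relative to C15, and a furyl carbinol tends to ring-expand to a pyranone on oxidation. This alternative addresses only the chain and leaves every ring problem of the chosen plan standing. On olefin geometry it is better; on the C15/C16 pair the chosen plan is better, because 37 brings both centres in defined form; on step count the two are comparable.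

Alternative 3: The cut is C9–C10. In the forward key step, Fe(acac)3 and PhSiH3 would transfer a hydrogen atom to the exocyclic methylene of the monocyclic enoate A7, and the tertiary C10 radical would add in a 6-exo closure to C9 of the 4-oxo-enoate to give the decalone A8. In its favour: one step forms ring B, the quaternary C10 and C9 with C11 already attached, so the correction of C9 that costs step 14 of the chosen plan is not needed; on this point the alternative is the better one. Against it: the face of attack at C10 rests on the C4/C5 substituents of a flexible monocycle; the C6 silyloxy centre must be set in an open-chain precursor; the C8 ketone of A8 needs a methyl group on the hindered axial face; and the acetic ester arm needs more homologation than the alkylation of step 13. On mechanism it is an irreversible radical closure under kinetic control, set against a reversible ionic closure that ends in a stabilised enolate. On step economy the two are about equal up to the decalin, and the alternative is longer after it.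

Key step: step 11

Remark on numbering: labdane locants are used for all ring compounds, monocyclic ones included (C18 = ester carbon on C4, C17 = methyl on C8, C11–C15 = chain, C16 = lactone O–CH carbon); α means the face opposite to the C10 methyl.

Remark on the chemistry: the sense of induction of the (R)-oxazolidinone (chelated s-cis imide, attack anti to benzyl), of the (R)-oxazaborolidine (alkenyl branch as the large group) and of the borane from (−)-α-pinene (as with simple aldehydes) is assumed to follow the usual models; the antipodal reagent would be used if it did not.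

## Steps

Step 1
Reactants: 1 methyl 2-(triphenylphosphoranylidene)propanoate; 2 glyoxylic acid monohydrate
Product: 3 (E)-4-methoxy-3-methyl-4-oxobut-2-enoic acid
Conditions: CH2Cl2, 0 °C → rt
Reagents that add atoms: none
Why: Wittig olefination of a stabilised ylide with an aldehyde should give the E olefin, with the two carboxyl groups trans and already differentiated as ester and acid.

Step 2
Reactants: 3 (E)-4-methoxy-3-methyl-4-oxobut-2-enoic acid; 4 (R)-4-benzyloxazolidin-2-one
Product: 6 (R)-4-benzyl-3-[(E)-4-methoxy-3-methyl-4-oxobut-2-enoyl]oxazolidin-2-one, via mixed pivalic anhydride 5 (not isolated)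
Conditions: PivCl, Et3N, THF, −20 °C; then LiCl, 4, rt
Reagents that add atoms: none
Why: N-acylation of the oxazolidinone through the mixed anhydride is the standard route to enoyl imides; the hindered pivaloyl carbonyl is not attacked.

Step 3
Reactants: 7 (E)-pent-3-en-2-one
Product: 8 (E)-triisopropyl(penta-1,3-dien-2-yloxy)silane
Conditions: TIPSOTf, Et3N, CH2Cl2, 0 °C
Reagents that add atoms: triisopropylsilyl triflate, CC(C)[Si](C(C)C)(C(C)C)OS(=O)(=O)C(F)(F)F
Why: Soft enolisation of the enone at the methyl group gives the cross-conjugated 2-silyloxy diene, and the E olefin is retained.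

Step 4
Reactants: 6 (R)-4-benzyl-3-[(E)-4-methoxy-3-methyl-4-oxobut-2-enoyl]oxazolidin-2-one; 8 (E)-triisopropyl(penta-1,3-dien-2-yloxy)silane
Product: 9 ring A cycloadduct: N-acyl oxazolidinone of 4α-methoxycarbonyl-4β,10β-dimethyl-2-(triisopropylsilyloxy)cyclohex-1-ene-5β-carboxylic acid
Conditions: Et2AlCl (1.4 equiv), CH2Cl2, −78 → −30 °C
Reagents that add atoms: none
Why: Auxiliary-controlled Diels–Alder reaction of the chelated s-cis imide: the nucleophilic CH2 terminus of the diene bonds to C4 (β to the activated imide), the diene adds anti to the benzyl group, and the E dienophile fixes C4 (α-ester, β-methyl) and C5 (β-acyl) as trans; the C10 configuration is of no consequence because step 7 removes it.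

Step 5
Reactants: 9 ring A cycloadduct
Product: 11 4α-methoxycarbonyl-4β,10β-dimethyl-2-(triisopropylsilyloxy)cyclohex-1-ene-5β-carboxylic acid, via peroxy acid 10 (not isolated)
Conditions: LiOH, H2O2, THF–H2O, 0 °C; Na2SO3; HCl to pH 4
Reagents that add atoms: hydrogen peroxide, OO
Why: Hydroperoxide cleaves hindered N-acyl oxazolidinones at the exocyclic carbonyl; the ester on the quaternary C4 and the hindered silyl enol ether should survive the cold, weakly basic medium, and the auxiliary is recovered.

Step 6
Reactants: 11 ring A carboxylic acid
Product: 12 dimethyl 4β,10β-dimethyl-2-(triisopropylsilyloxy)cyclohex-1-ene-4α,5β-dicarboxylate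
Conditions: TMSCHN2, MeOH–toluene, 0 °C
Reagents that add atoms: trimethylsilyldiazomethane, C[Si](C)(C)C=[N+]=[N-]
Why: Neutral O-methylation of the acid, so that neither C5 nor the enol ether is exposed to acid or base.

Step 7
Reactants: 12 ring A diester silyl enol ether
Product: 13 dimethyl 4β,10-dimethyl-2-oxocyclohex-1(10)-ene-4α,5β-dicarboxylate
Conditions: Pd(OAc)2 (1.05 equiv), MeCN, rt
Reagents that add atoms: none
Why: Saegusa–Ito oxidation: the regiodefined enol ether gives the oxo-π-allyl complex of divalent palladium at C1, and β-hydride elimination can only take the C10 hydrogen, which places the olefin at C1=C10 under neutral conditions that leave C5 untouched.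

Step 8
Reactants: 13 ring A enone
Product: 14 dimethyl 2α-hydroxy-4β,10-dimethylcyclohex-1(10)-ene-4α,5β-dicarboxylate (2S)
Conditions: (R)-2-methyl-CBS-oxazaborolidine (20 mol%), BH3·SMe2, THF, −20 °C
Reagents that add atoms: none
Why: Corey–Bakshi–Shibata 1,2-reduction; the catalyst (alkenyl branch as the large group) and the substrate (pseudoaxial C4 ester shielding the α face of the carbonyl) should both direct hydride to the β face, which sets the 2α-hydroxyl cis to the C4 ester.

Step 9
Reactants: 14 ring A allylic alcohol
Product: 16 dimethyl 4β,10β-dimethyl-10α-(2-oxopropyl)cyclohex-1-ene-4α,5β-dicarboxylate, via allyl isopropenyl ether 15 (not isolated)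
Conditions: 2-methoxypropene, PPTS (cat.), toluene, sealed tube, 130 °C
Reagents that add atoms: 2-methoxypropene, COC(C)=C
Why: Saucy–Marbet variant of the Claisen rearrangement: acid-catalysed exchange gives the allyl isopropenyl ether, and the suprafacial [3,3] shift delivers the acetonyl carbon to C10 on the face of the C2–O bond (α), which creates the quaternary centre with the methyl β and leaves the C2 oxygen behind as the C1=C2 olefin.

Step 10
Reactants: 16 ring A cyclohexene keto diester
Product: 17 ring A diester with C10 acetonyl group: dimethyl 4β,10β-dimethyl-10α-(2-oxopropyl)cyclohexane-4α,5β-dicarboxylate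
Conditions: H2 (1 atm), Pd/C, EtOAc, rt
Reagents that add atoms: none
Why: Heterogeneous hydrogenation of the disubstituted olefin; the ketone and the esters are not reduced and no stereocentre is created.

Step 11
Reactants: 17 ring A diester with C10 acetonyl group
Product: 18 trans-decalin-6,8-dione 18-methyl ester (4β,10β-dimethyl, 5α-H)
Conditions: KOt-Bu (2.5 equiv), THF (0.02 M), 0 °C → rt; then 1 M HCl
Reagents that add atoms: none
Why: The alkoxide forms the enolate of the methyl ketone at C7, which attacks the C6 ester carbonyl on C5; the tetrahedral intermediate loses methoxide, and deprotonation of the new 1,3-dione to its delocalised enolate makes the sequence irreversible in practice. The closest known reaction is the intramolecular Claisen (Dieckmann-type) condensation of a δ-keto ester to a cyclohexane-1,3-dione. Ring B closes in a 6-exo-trig mode by formation of C6–C7. No stereocentre is created; the ring-fusion carbon C5 becomes α to the C6 carbonyl, and its trans relationship to C10, present in 17 from steps 4 and 9, is also the more stable arrangement of the decalindione, so enolisation at C5 should not change it. The step needs selectivity between two enolates and two esters: the C7 enolate reaches the C6 ester through a six-membered chair, whereas it would reach the C18 ester only through a seven-membered ring. The C9 enolate could reach C18 only through a bridged five-membered transition state that puts both large groups axial and attacks an ester on a quaternary carbon. Dilution suppresses intermolecular aldol condensation of the methyl ketone.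

Step 12
Reactants: 19 3-methylbut-3-en-1-ol
Product: 20 4-iodo-2-methylbut-1-ene
Conditions: I2, PPh3, imidazole, CH2Cl2, 0 °C
Reagents that add atoms: iodine, II
Why: Appel-type substitution of the primary alcohol; the homoallylic position does not rearrange.

Step 13
Reactants: 18 trans-decalin-6,8-dione 18-methyl ester; 20 4-iodo-2-methylbut-1-ene
Product: 21 9α-(3-methylbut-3-enyl)-trans-decalin-6,8-dione 18-methyl ester (9-epi series)
Conditions: LDA (2.3 equiv), THF–DMPU, −78 → 0 °C; 20, −78 → 0 °C; aq. NH4Cl
Reagents that add atoms: none
Why: γ-Alkylation of a 1,3-dione dianion: the second deprotonation takes the C9 methylene and not the hindered C5 methine, and the primary iodide reacts at C9, expected on the α face trans to the C10 methyl; any 9β isomer converges in step 14, and elimination of 20 to the diene is the competing process.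

Step 14
Reactants: 21 9α-(3-methylbut-3-enyl) dione
Product: 23 9β-(3-methylbut-3-enyl)-trans-decalin-6,8-dione 18-methyl ester (9α-H), via bis-silyl dienol ether 22 (not isolated)
Conditions: TMSOTf (3 equiv), Et3N (4 equiv), CH2Cl2, 0 °C → rt; then 0.5 M HCl, THF, −20 °C
Reagents that add atoms: none
Why: Soft enolisation of a 1,3-dione to its 1,3-bis(silyloxy)diene makes C9 trigonal and relieves the axial chain; protonolysis then delivers hydrogen to the diene terminus C9 on the α face (axial, anti to the C10 methyl), so the chain ends equatorial and β, and the product no longer enolises toward C9.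

Step 15
Reactants: 23 9β-(3-methylbut-3-enyl) dione
Product: 24 9β-(3-methylbut-3-enyl)-8-(trifluoromethylsulfonyloxy)-7-en-6-one 18-methyl ester
Conditions: Tf2O, pyridine, CH2Cl2, −78 °C
Reagents that add atoms: trifluoromethanesulfonic anhydride, O=S(=O)(OS(=O)(=O)C(F)(F)F)C(F)(F)F
Why: O-sulfonylation of the dione enolate is irreversible and should take place at O8, whose neighbour C9 carries only a primary chain, and not at O6, which is eclipsed by C5 with the quaternary C4 and its ester.

Step 16
Reactants: 24 8-triflyloxy-7-en-6-one
Product: 25 9β-(3-methylbut-3-enyl)-8-methyl-7-en-6-one 18-methyl ester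
Conditions: Me2CuLi (from MeLi, CuI), THF, −78 °C
Reagents that add atoms: lithium dimethylcuprate, [Li+].C[Cu-]C
Why: Addition–elimination of a cuprate to a β-triflyloxy enone gives the β-methyl enone; the hindered ester and the isolated olefin do not react at this temperature, and C9 is not deprotonated.

Step 17
Reactants: 25 8-methyl-7-en-6-one
Product: 26 7α,8α-epoxy-9β-(3-methylbut-3-enyl)-8β-methyl-6-one 18-methyl ester
Conditions: 30% H2O2, NaOH (cat.), MeOH, 0 °C → rt
Reagents that add atoms: hydrogen peroxide, OO
Why: Weitz–Scheffer epoxidation: hydroperoxide adds to C8 on the α face, away from the syn-axial C10 methyl, and closes the epoxide on that face; the electron-rich side-chain olefin is inert to the nucleophilic oxidant.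

Step 18
Reactants: 26 7α,8α-epoxy-6-one
Product: 27 8α-hydroxy-9β-(3-methylbut-3-enyl)-8β-methyl-6-one 18-methyl ester
Conditions: SmI2 (2.2 equiv), THF–MeOH, −90 °C
Reagents that add atoms: none
Why: Reductive opening of an α,β-epoxy ketone by two single-electron transfers cleaves the C7–O bond α to the carbonyl and leaves O8 in place with its configuration; the enolate is protonated by methanol before it can eliminate.

Step 19
Reactants: 27 8α-hydroxy-6-one
Product: 28 6α,8α-dihydroxy-9β-(3-methylbut-3-enyl)-8β-methyl-trans-decalin 18-methyl ester
Conditions: SmI2 (2.5 equiv), H2O, Et3N, THF, 0 °C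
Reagents that add atoms: none
Why: Single-electron (ketyl) reduction of the ketone, as in dissolving-metal reductions: the oxygen bound to trivalent samarium should settle equatorial (α) and hydrogen should enter on the axial β site, which hydride reagents cannot reach past three syn-axial methyls; the limited amount of reductant should spare the hindered ester.

Step 20
Reactants: 29 prop-2-en-1-ol
Product: 30 3-(methoxymethoxy)prop-1-ene
Conditions: MOMCl, i-Pr2NEt, CH2Cl2, 0 °C → rt
Reagents that add atoms: chloromethyl methyl ether, COCCl
Why: Standard acetal protection of a primary alcohol; the acetal later directs lithiation to the Z-alkoxyallyl anion.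

Step 21
Reactants: 31 methyl 4-hydroxybut-2-ynoate
Product: 32 methyl 4-oxobut-2-ynoate
Conditions: Dess–Martin periodinane, CH2Cl2, 0 °C
Reagents that add atoms: none
Why: Mild, non-basic oxidation of a propargylic alcohol; the sensitive ynal is used at once in solution.

Step 22
Reactants: 30 3-(methoxymethoxy)prop-1-ene; 32 methyl 4-oxobut-2-ynoate
Product: 34 methyl (4S,5S)-4-hydroxy-5-(methoxymethoxy)hept-6-en-2-ynoate, via alkoxyallylborane 33 (not isolated)
Conditions: s-BuLi, THF, −78 °C; (+)-Ipc2BOMe; BF3·OEt2; 32, −78 °C; ethanolamine
Reagents that add atoms: none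
Why: Brown alkoxyallylboration: the Z-γ-alkoxyallylborane adds to the aldehyde through a chair transition state, so the Z geometry gives the threo 4,5-pair and the isopinocampheyl groups from (−)-α-pinene select the aldehyde face that gives 4S; the borane does not add to the ynoate, and the non-oxidative work-up avoids alkaline peroxide.

Step 23
Reactants: 34 methyl (4S,5S)-4-hydroxy-5-(methoxymethoxy)hept-6-en-2-ynoate
Product: 36 (5S)-5-[(1S)-1-(methoxymethoxy)prop-2-en-1-yl]-4-methylfuran-2(5H)-one, via Z-hydroxy enoate 35 (not isolated)
Conditions: Me2CuLi (3 equiv), THF, −78 °C; aq. NH4Cl, → rt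
Reagents that add atoms: lithium dimethylcuprate, [Li+].C[Cu-]C
Why: syn-Carbocupration of the ynoate puts the methyl on the β-carbon and leaves the carbinol carbon cis to the ester, so the Z-hydroxy enoate lactonises on work-up to the 4-methylbutenolide without touching the two stereocentres.

Step 24
Reactants: 36 butenolide methoxymethyl ether
Product: 37 (5S)-5-[(1S)-1-hydroxyprop-2-en-1-yl]-4-methylfuran-2(5H)-one
Conditions: HCl (cat.), MeOH, 40 °C
Reagents that add atoms: none
Why: Acid-catalysed acetal exchange with methanol; the butenolide is stable to acid, and the base-sensitive C16–H is never exposed to base.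

Step 25
Reactants: 28 6α,8α-diol with 9β-(3-methylbut-3-enyl) chain; 37 (5S)-5-[(1S)-1-hydroxyprop-2-en-1-yl]-4-methylfuran-2(5H)-one
Product: 38 CNP0104474.1
Conditions: second-generation Hoveyda–Grubbs catalyst, RuCl2(SIMes)(=CH–C6H4–2-Oi-Pr) (10 mol%), 37 (3 equiv), CH2Cl2, 40 °C
Reagents that add atoms: none
Why: Olefin cross-metathesis between a 1,1-disubstituted olefin that does not homodimerise and an excess of a secondary allylic alcohol; the trisubstituted product should form mainly as the less strained E isomer, and the electron-poor butenolide olefin and the free hydroxyls are tolerated.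

## Compound list

1 | methyl 2-(triphenylphosphoranylidene)propanoate | COC(=O)C(C)=P(c1ccccc1)(c1ccccc1)c1ccccc1 | starting material
2 | glyoxylic acid monohydrate | OC(O)C(=O)O | starting material
3 | (E)-4-methoxy-3-methyl-4-oxobut-2-enoic acid | COC(=O)/C(C)=C/C(=O)O | intermediate
4 | (R)-4-benzyloxazolidin-2-one | O=C1N[C@H](Cc2ccccc2)CO1 | starting material
5 | mixed pivalic anhydride of 3 | COC(=O)/C(C)=C/C(=O)OC(=O)C(C)(C)C | intermediate
6 | (R)-4-benzyl-3-[(E)-4-methoxy-3-methyl-4-oxobut-2-enoyl]oxazolidin-2-one | COC(=O)/C(C)=C/C(=O)N1[C@H](Cc2ccccc2)COC1=O | intermediate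
7 | (E)-pent-3-en-2-one | C/C=C/C(C)=O | starting material
8 | (E)-triisopropyl(penta-1,3-dien-2-yloxy)silane | C/C=C/C(=C)O[Si](C(C)C)(C(C)C)C(C)C | intermediate
9 | ring A cycloadduct (imide; 4α-CO2Me, 4β-CH3, 5β-acyl, 10β-CH3, C1=C2 silyl enol ether) | COC(=O)[C@]1(C)CC(O[Si](C(C)C)(C(C)C)C(C)C)=C[C@@H](C)[C@H]1C(=O)N1[C@H](Cc2ccccc2)COC1=O | intermediate
10 | ring A peroxy acid | COC(=O)[C@]1(C)CC(O[Si](C(C)C)(C(C)C)C(C)C)=C[C@@H](C)[C@H]1C(=O)OO | intermediate
11 | ring A carboxylic acid (free 5β-CO2H) | COC(=O)[C@]1(C)CC(O[Si](C(C)C)(C(C)C)C(C)C)=C[C@@H](C)[C@H]1C(=O)O | intermediate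
12 | ring A diester silyl enol ether | COC(=O)[C@]1(C)CC(O[Si](C(C)C)(C(C)C)C(C)C)=C[C@@H](C)[C@H]1C(=O)OC | intermediate
13 | ring A enone (2-oxo-1(10)-ene) | COC(=O)[C@]1(C)CC(=O)C=C(C)[C@H]1C(=O)OC | intermediate
14 | ring A allylic alcohol (2α-OH, 2S) | COC(=O)[C@]1(C)C[C@H](O)C=C(C)[C@H]1C(=O)OC | intermediate
15 | ring A allyl isopropenyl ether | COC(=O)[C@]1(C)C[C@H](OC(C)=C)C=C(C)[C@H]1C(=O)OC | intermediate
16 | ring A cyclohex-1-ene keto diester (10α-acetonyl, 10β-CH3) | COC(=O)[C@]1(C)CC=C[C@](C)(CC(C)=O)[C@H]1C(=O)OC | intermediate
17 | ring A diester with C10 acetonyl group | COC(=O)[C@]1(C)CCC[C@](C)(CC(C)=O)[C@H]1C(=O)OC | intermediate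
18 | trans-decalin-6,8-dione 18-methyl ester | COC(=O)[C@]1(C)CCC[C@@]2(C)[C@H]1C(=O)CC(=O)C2 | intermediate
19 | 3-methylbut-3-en-1-ol | C=C(C)CCO | starting material
20 | 4-iodo-2-methylbut-1-ene | C=C(C)CCI | intermediate
21 | 9α-(3-methylbut-3-enyl)-6,8-dione (9-epi) | COC(=O)[C@]1(C)CCC[C@@]2(C)[C@H]1C(=O)CC(=O)[C@H]2CCC(C)=C | intermediate
22 | 6,8-bis(trimethylsilyloxy)-6,8(9)-diene | COC(=O)[C@]1(C)CCC[C@@]2(C)[C@H]1C(O[Si](C)(C)C)=CC(O[Si](C)(C)C)=C2CCC(C)=C | intermediate
23 | 9β-(3-methylbut-3-enyl)-6,8-dione | COC(=O)[C@]1(C)CCC[C@@]2(C)[C@H]1C(=O)CC(=O)[C@@H]2CCC(C)=C | intermediate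
24 | 8-triflyloxy-7-en-6-one | COC(=O)[C@]1(C)CCC[C@@]2(C)[C@H]1C(=O)C=C(OS(=O)(=O)C(F)(F)F)[C@@H]2CCC(C)=C | intermediate
25 | 8-methyl-7-en-6-one | COC(=O)[C@]1(C)CCC[C@@]2(C)[C@H]1C(=O)C=C(C)[C@@H]2CCC(C)=C | intermediate
26 | 7α,8α-epoxy-6-one | COC(=O)[C@]1(C)CCC[C@@]2(C)[C@H]1C(=O)[C@H]3O[C@@]3(C)[C@@H]2CCC(C)=C | intermediate
27 | 8α-hydroxy-8β-methyl-6-one | COC(=O)[C@]1(C)CCC[C@@]2(C)[C@H]1C(=O)C[C@@](C)(O)[C@@H]2CCC(C)=C | intermediate
28 | 6α,8α-diol | COC(=O)[C@]1(C)CCC[C@@]2(C)[C@H]1[C@@H](O)C[C@@](C)(O)[C@@H]2CCC(C)=C | intermediate
29 | prop-2-en-1-ol | C=CCO | starting material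
30 | 3-(methoxymethoxy)prop-1-ene | C=CCOCOC | intermediate
31 | methyl 4-hydroxybut-2-ynoate | COC(=O)C#CCO | starting material
32 | methyl 4-oxobut-2-ynoate | COC(=O)C#CC=O | intermediate
33 | [(Z)-3-(methoxymethoxy)allyl]diisopinocampheylborane (from (−)-α-pinene) | COCO/C=C\CB([C@H]1C[C@H]2C[C@H](C2(C)C)[C@@H]1C)[C@H]1C[C@H]2C[C@H](C2(C)C)[C@@H]1C | intermediate
34 | methyl (4S,5S)-4-hydroxy-5-(methoxymethoxy)hept-6-en-2-ynoate | C=C[C@H](OCOC)[C@@H](O)C#CC(=O)OC | intermediate
35 | methyl (2Z,4S,5S)-4-hydroxy-5-(methoxymethoxy)-3-methylhepta-2,6-dienoate | C=C[C@H](OCOC)[C@@H](O)/C(C)=C\C(=O)OC | intermediate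
36 | (5S)-5-[(1S)-1-(methoxymethoxy)prop-2-en-1-yl]-4-methylfuran-2(5H)-one | C=C[C@H](OCOC)[C@H]1OC(=O)C=C1C | intermediate
37 | (5S)-5-[(1S)-1-hydroxyprop-2-en-1-yl]-4-methylfuran-2(5H)-one | C=C[C@H](O)[C@H]1OC(=O)C=C1C | intermediate
38 | CNP0104474.1: methyl (13E,15S)-6α,8α,15-trihydroxy-15-[(2S)-3-methyl-5-oxo-2,5-dihydrofuran-2-yl]labd-13-en-18-oate skeleton as drawn | COC(=O)[C@]1(C)CCC[C@@]2(C)[C@H]1[C@@H](O)C[C@@](C)(O)[C@@H]2CC/C(C)=C/[C@H](O)[C@H]1OC(=O)C=C1C | target

## Step count and least certain steps

Total: 25 steps. Longest linear sequence: 18 steps (steps 1, 2, 4–11, 13–19 and 25).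

Step 11 (key step). The most likely failure is slow acylation at the hindered C6 ester, which would let intermolecular aldol condensation of the methyl ketone compete, or enolisation at C5 before ring closure, which would lead to the cis-fused dione. Fallback, from 17 back to 18: the less hindered C6 ester is saponified selectively (LiOH, THF–H2O) to the ring A 5β-carboxylic acid F1; carbonyldiimidazole converts it into the acyl imidazole F2; LiHMDS (2.2 equiv, THF, −78 °C) then closes ring B by C-acylation of the C7 enolate with the activated acyl group and returns to 18.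

Step 4. The β,β-disubstituted acyl oxazolidinone may react too slowly, so that a stepwise Mukaiyama–Michael addition without ring closure or a loss of regiocontrol takes over. Fallback, from 8 back to 11: methyl tiglate is oxidised with SeO2 to methyl (E)-2-methyl-4-oxobut-2-enoate F3, in which the aldehyde on C5 is the controlling acceptor; cycloaddition with 8 under a chiral oxazaborolidinium triflimide catalyst gives the ring A aldehyde F4; buffered NaClO2 oxidation (2-methylbut-2-ene) returns to 11.

Step 9 (with step 8). Poor facial selectivity in the reduction, or ionisation and elimination of the allylic ether during heating, would erode or destroy the C10 configuration. Fallback, from 13 back to 17: Sakurai addition of trimethyl(2-methylallyl)silane (TiCl4, CH2Cl2, −78 °C) to the enone, anti to the C5 ester, gives the 10α-(2-methylallyl) ketone F5; condensation with tosylhydrazide gives the tosylhydrazone F6; reduction with catecholborane and NaOAc removes the C2 oxygen to give the methallyl diester F7; ozonolysis (O3, then Me2S) unveils the methyl ketone and returns to 17.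

Step 14 (with step 13). The second enolisation may take the C5 hydrogen and not the C9 hydrogen, so that C9 is not inverted; the silylated cation may also be captured by the pendant olefin. Fallback, from 18 back to 23: the dianion of 18 is sulfenylated with PhSSPh to the 9α-phenylthio dione F8; a second dianion alkylation with 20 gives the 9-alkyl-9-phenylthio dione F9, with the chain trans to the C10 methyl; reductive desulfurisation with aluminium amalgam (THF–H2O) generates the C8 enol, which is protonated at C9 from the α face, and returns to 23.

Step 19. Hydrogen may be delivered to C6 from the open α face, giving the axial alcohol, or the reductant may attack the ester. Fallback, from 27 back to 28: NaBH4 (MeOH, 0 °C) gives the 6β-alcohol F10; Mitsunobu inversion with 4-nitrobenzoic acid (PPh3, DIAD) gives the 6α-(4-nitrobenzoate) F11; K2CO3 in MeOH removes the ester and returns to 28.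

Step 25. Metathesis of the 1,1-disubstituted olefin may be sluggish, with homodimerisation or isomerisation of 37 and incomplete E selectivity. Fallback, from 28 to 38: cross-metathesis of 28 with crotonaldehyde (same catalyst) gives the E-enal F12; 4-methylfuran-2(5H)-one is silylated (TIPSOTf, Et3N) to 4-methyl-2-(triisopropylsilyloxy)furan F13; a vinylogous Mukaiyama aldol addition of F13 to F12 under a chiral BINOL–Ti(Oi-Pr)4 catalyst, chosen for the 15S,16S threo adduct and followed by separation of diastereomers, gives 38.

## Further compounds

F1 | step 11 | ring A 5β-carboxylic acid (C18 methyl ester, C10 acetonyl) | COC(=O)[C@]1(C)CCC[C@](C)(CC(C)=O)[C@H]1C(=O)O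
F2 | step 11 | ring A acyl imidazole | COC(=O)[C@]1(C)CCC[C@](C)(CC(C)=O)[C@H]1C(=O)n1ccnc1
F3 | step 4 | methyl (E)-2-methyl-4-oxobut-2-enoate | COC(=O)/C(C)=C/C=O
F4 | step 4 | ring A aldehyde cycloadduct | COC(=O)[C@]1(C)CC(O[Si](C(C)C)(C(C)C)C(C)C)=C[C@@H](C)[C@H]1C=O
F5 | step 9 | 10α-(2-methylallyl) 2-ketone | COC(=O)[C@]1(C)CC(=O)C[C@](C)(CC(C)=C)[C@H]1C(=O)OC
F6 | step 9 | tosylhydrazone of F5 | COC(=O)[C@]1(C)CC(=NNS(=O)(=O)c2ccc(C)cc2)C[C@](C)(CC(C)=C)[C@H]1C(=O)OC
F7 | step 9 | ring A diester with 10α-(2-methylallyl) group | COC(=O)[C@]1(C)CCC[C@](C)(CC(C)=C)[C@H]1C(=O)OC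
F8 | step 14 | 9α-phenylthio-6,8-dione | COC(=O)[C@]1(C)CCC[C@@]2(C)[C@H]1C(=O)CC(=O)[C@H]2Sc1ccccc1
F9 | step 14 | 9α-(3-methylbut-3-enyl)-9β-phenylthio-6,8-dione | COC(=O)[C@]1(C)CCC[C@@]2(C)[C@H]1C(=O)CC(=O)[C@]2(CCC(C)=C)Sc1ccccc1
F10 | step 19 | 6β,8α-diol | COC(=O)[C@]1(C)CCC[C@@]2(C)[C@H]1[C@H](O)C[C@@](C)(O)[C@@H]2CCC(C)=C
F11 | step 19 | 6α-(4-nitrobenzoate) of 28 | COC(=O)[C@]1(C)CCC[C@@]2(C)[C@H]1[C@@H](OC(=O)c1ccc(cc1)[N+](=O)[O-])C[C@@](C)(O)[C@@H]2CCC(C)=C
F12 | step 25 | (13E)-enal from 28 | COC(=O)[C@]1(C)CCC[C@@]2(C)[C@H]1[C@@H](O)C[C@@](C)(O)[C@@H]2CC/C(C)=C/C=O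
F13 | step 25 | 4-methyl-2-(triisopropylsilyloxy)furan | Cc1coc(O[Si](C(C)C)(C(C)C)C(C)C)c1
A1 | alternative 1 | (+)-sclareolide | CC1(C)CCC[C@@]2(C)[C@H]1CC[C@@]3(C)OC(=O)C[C@H]23
A2 | alternative 1 | 6α-hydroxysclareolide | CC1(C)CCC[C@@]2(C)[C@H]1[C@@H](O)C[C@@]3(C)OC(=O)C[C@H]23
A3 | alternative 1 | 6α,18-epoxysclareolide | C[C@@]14CCC[C@@]2(C)[C@H]1[C@@H](OC4)C[C@@]3(C)OC(=O)C[C@H]23
A4 | alternative 2 | 6α,8α-bis(triethylsilyloxy) decalin ester with 9β-(but-3-ynyl) chain | COC(=O)[C@]1(C)CCC[C@@]2(C)[C@H]1[C@@H](O[Si](CC)(CC)CC)C[C@@](C)(O[Si](CC)(CC)CC)[C@@H]2CCC#C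
A5 | alternative 2 | 3-methylfuran-2-carbaldehyde | Cc1ccoc1C=O
A6 | alternative 2 | E-allylic furyl carbinol | COC(=O)[C@]1(C)CCC[C@@]2(C)[C@H]1[C@@H](O[Si](CC)(CC)CC)C[C@@](C)(O[Si](CC)(CC)CC)[C@@H]2CC/C(C)=C/[C@H](O)c1occc1C
A7 | alternative 3 | monocyclic 10-methylene ester with 4-oxo-enoate chain | COC(=O)[C@]1(C)CCCC(=C)[C@H]1[C@@H](O[Si](C)(C)C(C)(C)C)CC(=O)/C=C/C(=O)OC
A8 | alternative 3 | trans-decalin 8-ketone with C9 acetic ester arm | COC(=O)[C@]1(C)CCC[C@@]2(C)[C@H]1[C@@H](O[Si](C)(C)C(C)(C)C)CC(=O)[C@@H]2CC(=O)OC
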